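**Plan**
1. Cuts: the acetate C–O bond; then the C–C bond between the acetoxy-bearing carbon and the methylidene-bearing carbon (alkenyl bromide 16 + aldehyde 27); then the ring C2=C3 bond of the cyclohexenone (2,6-diketone 13). The diketone is traced to δ-lactone 11, and the butenolide of 27 to geranylacetone.
2. Enabling feature: in the enone C1(=O)–C2H=C3(CH3), C1 and C3 are 1,5-related through C6–C5–C4. The carbocycle is therefore a δ-lactone with C2 in place of the ring oxygen (lactone C=O = C3; lactone O–CH(CH3) = C1 and its methyl = C2).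
3. Forward: lactone ring by ring-closing metathesis; the C5 methyl, then the C4 chain and C4 methyl are set on the lactone; MeLi opening and oxidation give the diketone, which the aldol condensation re-closes as the carbocycle. The butenolide ring is closed by intramolecular HWE; the fragments are joined by a Nozaki–Hiyama–Kishi coupling; acetylation is last.
4. Stereochemistry: C5 by 1,3-induction from the (R)-carbinol of commercial (R)-pent-4-en-2-ol (a temporary centre that ends as the ring C=O); quaternary C4 by alkylation anti to the C5 methyl; the acetoxy carbinol by ligand control in the coupling; the (E)-alkene comes with geranylacetone.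

Key step: step 9

Assumption: in step 14 the (4S)-oxazoline–sulfonamide ligand is taken to direct the alkenyl group to the Si face of the aldehyde (which gives the (R)-carbinol); if the sense proves opposite, its (4R)-enantiomer is used and nothing else changes.

**Step 1**
Reactants: 1 (R)-pent-4-en-2-ol; 2 acryloyl chloride
Product: 3 (R)-pent-4-en-2-yl prop-2-enoate
Conditions: Et3N, DMAP (cat.), CH2Cl2, 0 °C to rt
Reagents that add atoms: none
Why: DMAP-catalysed O-acylation of a secondary alcohol by an acid chloride; the C–O bond at the stereocentre is not broken, so (R) is kept.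

**Step 2**
Reactants: 3 (R)-pent-4-en-2-yl prop-2-enoate
Product: 4 (R)-6-methyl-5,6-dihydro-2H-pyran-2-one
Conditions: second-generation Grubbs catalyst (3 mol%), CH2Cl2 (0.01 M), 40 °C
Reagents that add atoms: none
Why: Ring-closing metathesis of an acrylate with a terminal alkene should close the unsaturated δ-lactone with loss of ethylene; the stereocentre is not involved.

**Step 3**
Reactants: 4 (R)-6-methyl-5,6-dihydro-2H-pyran-2-one
Product: 5 (4R,6R)-4,6-dimethyltetrahydro-2H-pyran-2-one
Conditions: Me2CuLi (from MeLi and CuI), Et2O, −78 to −20 °C; aq. NH4Cl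
Reagents that add atoms: lithium dimethylcuprate, [Li+].C[Cu-]C
Why: Conjugate addition of a Gilman cuprate to an α,β-unsaturated δ-lactone; the methyl should add axially to the half-chair with the C6 methyl pseudo-equatorial, anti to it (1,3-induction), giving the trans-4,6 lactone with new C4 (R).

**Step 4**
Reactants: 6 3-bromobut-3-en-1-ol
Product: 7 3-bromobut-3-en-1-yl trifluoromethanesulfonate
Conditions: Tf2O, 2,6-lutidine, CH2Cl2, −78 °C; short silica plug, used at once
Reagents that add atoms: trifluoromethanesulfonic anhydride, O=S(=O)(OS(=O)(=O)C(F)(F)F)C(F)(F)F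
Why: O-sulfonylation of a primary alcohol gives an alkylating agent reactive enough for a lactone enolate at −78 °C, where E2 loss to the diene should be slow.

**Step 5**
Reactants: 5 (4R,6R)-4,6-dimethyltetrahydro-2H-pyran-2-one; 7 3-bromobut-3-en-1-yl trifluoromethanesulfonate
Product: 9 (3S,4R,6R)-3-(3-bromobut-3-en-1-yl)-4,6-dimethyltetrahydro-2H-pyran-2-one, via lithium enolate 8 (not isolated)
Conditions: LiN(iPr)2 (1.05 equiv), THF, −78 °C; then 7, −78 to −40 °C
Reagents that add atoms: none
Why: Enolate alkylation (SN2) of a δ-lactone with a primary triflate; the chain should enter anti to the C4 methyl (3,4-trans), a centre that is planarised again in step 6.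

**Step 6**
Reactants: 9 (3S,4R,6R)-3-(3-bromobut-3-en-1-yl)-4,6-dimethyltetrahydro-2H-pyran-2-one
Product: 11 (3R,4R,6R)-3-(3-bromobut-3-en-1-yl)-3,4,6-trimethyltetrahydro-2H-pyran-2-one, via lithium enolate 10 (not isolated)
Conditions: LiN(iPr)2 (1.2 equiv), THF, −78 to −40 °C; then MeI, DMPU, −78 to −20 °C
Reagents that add atoms: iodomethane, CI
Why: Second enolate alkylation builds the quaternary centre; in enolate 10 the C4 methyl should sit pseudo-axial (relief of A1,2 strain against the C3 chain, C6 methyl equatorial) and shield one face, so MeI enters anti to it, leaving CH3 trans and the chain cis to the C4 methyl, i.e. (3R).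

**Step 7**
Reactants: 11 (3R,4R,6R)-3-(3-bromobut-3-en-1-yl)-3,4,6-trimethyltetrahydro-2H-pyran-2-one
Product: 12 (3R,4R,6R)-3-(3-bromobut-3-en-1-yl)-6-hydroxy-3,4-dimethylheptan-2-one (open form; may rest as its cyclic hemiketal)
Conditions: MeLi (1.2 equiv), THF, −78 °C; aq. NH4Cl
Reagents that add atoms: methyllithium, [Li]C
Why: 1,2-addition of MeLi to a lactone should stop at the ketone stage because the lithium hemiketal of this α,α-disubstituted lactone does not collapse at −78 °C; MeLi does not exchange with an alkenyl bromide at this temperature, and no stereocentre is touched.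

**Step 8**
Reactants: 12 (3R,4R,6R)-3-(3-bromobut-3-en-1-yl)-6-hydroxy-3,4-dimethylheptan-2-one
Product: 13 (3R,4R)-3-(3-bromobut-3-en-1-yl)-3,4-dimethylheptane-2,6-dione
Conditions: Dess–Martin periodinane (1.5 equiv), pyridine, CH2Cl2, rt
Reagents that add atoms: none
Why: Dess–Martin oxidation of the secondary alcohol of the open tautomer (the hemiketal carbon bears no hydrogen and drains through ring opening); it removes the temporary stereocentre once it has done its work.

**Step 9**
Reactants: 13 (3R,4R)-3-(3-bromobut-3-en-1-yl)-3,4-dimethylheptane-2,6-dione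
Product: 16 (4R,5R)-4-(3-bromobut-3-en-1-yl)-3,4,5-trimethylcyclohex-2-en-1-one, via enamine 14 (not isolated), via ketol 15 (not isolated)
Conditions: pyrrolidine (30 mol%), AcOH (30 mol%), toluene, 80 °C
Reagents that add atoms: none
Why: Pyrrolidine should condense only with the unhindered C6 ketone of 13 (the C2 ketone is flanked by the quaternary carbon) to give enamine 14, whose terminal CH2 (C7) adds to the C2 carbonyl; hydrolysis of the iminium ion gives ketol 15, which loses water under the same amine–acid catalysis to give the conjugated enone 16. The closest known reaction type is the amine-catalysed intramolecular aldol condensation of a 1,5-diketone, the second half of a Robinson annulation. The six-membered ring closes in the 6-(enolendo)-exo-trig mode. No new stereocentre is formed, and the two existing ones cannot epimerise, because the quaternary carbon has no hydrogen and the CH(CH3) carbon is β, not α, to both carbonyls. The step needs regioselectivity between the two aldol directions (C7 onto C2 against C1 onto C6); the quaternary centre secures it by blocking enamine formation at C2, so only the C6 ketone becomes the nucleophile, and its other enamine (towards C5) could only close a four-membered ring. The buffered, non-basic medium should also avoid retro-Michael cleavage of the bond between the two stereocentres.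

**Step 10**
Reactants: 17 (5E)-6,10-dimethylundeca-5,9-dien-2-one (geranylacetone)
Product: 19 (5E)-8-(3,3-dimethyloxiran-2-yl)-6-methyloct-5-en-2-one (racemic at the oxirane carbon), via bromohydrin 18 (not isolated)
Conditions: NBS (1.05 equiv), THF/H2O, 0 °C; then K2CO3, MeOH, rt
Reagents that add atoms: water, O
Why: Bromohydrin formation in aqueous medium should pick the terminal, most exposed trisubstituted alkene (water opens the bromonium ion at the tertiary carbon), and base then closes the epoxide; its stereocentre is cut out in step 13, so the racemate serves.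

**Step 11**
Reactants: 19 (5E)-8-(3,3-dimethyloxiran-2-yl)-6-methyloct-5-en-2-one
Product: 22 (5E)-1-bromo-8-(3,3-dimethyloxiran-2-yl)-6-methyloct-5-en-2-one, via lithium enolate 20 (not isolated), via silyl enol ether 21 (not isolated)
Conditions: LiN(iPr)2, Me3SiCl (in situ quench), THF, −78 °C; crude 21 taken up in THF; then NBS, −78 to 0 °C
Reagents that add atoms: N-bromosuccinimide, O=C1CCC(=O)N1Br
Why: Kinetic deprotonation of the methyl ketone at CH3 with in situ silylation, then electrophilic bromination of the silyl enol ether, which should react with NBS much faster than the trisubstituted alkene.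

**Step 12**
Reactants: 22 (5E)-1-bromo-8-(3,3-dimethyloxiran-2-yl)-6-methyloct-5-en-2-one; 23 diethylphosphonoacetic acid
Product: 25 4-[(3E)-6-(3,3-dimethyloxiran-2-yl)-4-methylhex-3-en-1-yl]furan-2(5H)-one, via keto ester 24 (not isolated)
Conditions: K2CO3 (3 equiv), 18-crown-6 (cat.), MeCN, rt to 50 °C
Reagents that add atoms: none
Why: The carboxylate displaces the α-bromo ketone (SN2), and the phosphonate anion of the resulting ester should close the five-membered ring on the ketone by intramolecular Horner–Wadsworth–Emmons olefination, which leaves no E/Z question.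

**Step 13**
Reactants: 25 4-[(3E)-6-(3,3-dimethyloxiran-2-yl)-4-methylhex-3-en-1-yl]furan-2(5H)-one
Product: 27 (4E)-4-methyl-7-(5-oxo-2,5-dihydrofuran-3-yl)hept-4-enal, via diol 26 (not isolated)
Conditions: H5IO6 (1.3 equiv), THF/H2O, 0 °C to rt
Reagents that add atoms: none
Why: Acid-catalysed hydrolysis of the epoxide to the vicinal diol and Malaprade glycol cleavage by periodic acid in one flask; the trisubstituted alkene and the butenolide should be inert, and the aldehyde is used directly.

**Step 14**
Reactants: 16 (4R,5R)-4-(3-bromobut-3-en-1-yl)-3,4,5-trimethylcyclohex-2-en-1-one; 27 (4E)-4-methyl-7-(5-oxo-2,5-dihydrofuran-3-yl)hept-4-enal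
Product: 28 (4R,5R)-4-[(4R,7E)-4-hydroxy-7-methyl-3-methylidene-10-(5-oxo-2,5-dihydrofuran-3-yl)dec-7-en-1-yl]-3,4,5-trimethylcyclohex-2-en-1-one
Conditions: CrCl2 (4 equiv), NiCl2 (5 mol%), N-[2-((4S)-4-isopropyl-4,5-dihydrooxazol-2-yl)-6-methylphenyl]methanesulfonamide (4.4 equiv), Et3N, THF/MeCN, rt
Reagents that add atoms: none
Why: Nozaki–Hiyama–Kishi coupling, in which zerovalent nickel inserts into the C–Br bond, the alkenyl group passes to trivalent chromium and the alkenylchromium adds to the aldehyde only (enone and butenolide untouched); the sulfonamide ligand on chromium should direct addition to the Si face and so give the (R)-carbinol by reagent control, the ring stereocentres being remote.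

**Step 15**
Reactants: 28 (4R,5R)-4-[(4R,7E)-4-hydroxy-7-methyl-3-methylidene-10-(5-oxo-2,5-dihydrofuran-3-yl)dec-7-en-1-yl]-3,4,5-trimethylcyclohex-2-en-1-one
Product: 29 (4R,7E)-7-methyl-3-methylidene-10-(5-oxo-2,5-dihydrofuran-3-yl)-1-[(1R,6R)-1,2,6-trimethyl-4-oxocyclohex-2-en-1-yl]dec-7-en-4-yl acetate (CNP0204194.1)
Conditions: Ac2O, pyridine, DMAP (cat.), CH2Cl2, 0 °C to rt
Reagents that add atoms: acetic anhydride, CC(=O)OC(C)=O
Why: DMAP-catalysed acetylation of the secondary allylic alcohol at oxygen, with retention at the carbinol carbon.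

**Compound list**
1 | (R)-pent-4-en-2-ol | C[C@@H](O)CC=C | starting material
2 | acryloyl chloride | C=CC(=O)Cl | starting material
3 | (R)-pent-4-en-2-yl prop-2-enoate | C=CC(=O)O[C@H](C)CC=C | intermediate
4 | (R)-6-methyl-5,6-dihydro-2H-pyran-2-one | O=C1C=CC[C@@H](C)O1 | intermediate
5 | (4R,6R)-4,6-dimethyltetrahydro-2H-pyran-2-one (trans) | O=C1C[C@H](C)C[C@@H](C)O1 | intermediate
6 | 3-bromobut-3-en-1-ol | C=C(Br)CCO | starting material
7 | 3-bromobut-3-en-1-yl trifluoromethanesulfonate | C=C(Br)CCOS(=O)(=O)C(F)(F)F | intermediate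
8 | lithium (4R,6R)-4,6-dimethyl-5,6-dihydro-4H-pyran-2-olate (lithium enolate of 5) | [Li]OC1=C[C@H](C)C[C@@H](C)O1 | intermediate (not isolated)
9 | (3S,4R,6R)-3-(3-bromobut-3-en-1-yl)-4,6-dimethyltetrahydro-2H-pyran-2-one | C=C(Br)CC[C@@H]1C(=O)O[C@H](C)C[C@H]1C | intermediate
10 | lithium (4R,6R)-3-(3-bromobut-3-en-1-yl)-4,6-dimethyl-5,6-dihydro-4H-pyran-2-olate (lithium enolate of 9) | [Li]OC1=C(CCC(Br)=C)[C@H](C)C[C@@H](C)O1 | intermediate (not isolated)
11 | (3R,4R,6R)-3-(3-bromobut-3-en-1-yl)-3,4,6-trimethyltetrahydro-2H-pyran-2-one | C=C(Br)CC[C@@]1(C)C(=O)O[C@H](C)C[C@H]1C | intermediate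
12 | (3R,4R,6R)-3-(3-bromobut-3-en-1-yl)-6-hydroxy-3,4-dimethylheptan-2-one | C=C(Br)CC[C@@]([C@H](C)C[C@@H](C)O)(C)C(C)=O | intermediate
13 | (3R,4R)-3-(3-bromobut-3-en-1-yl)-3,4-dimethylheptane-2,6-dione | C=C(Br)CC[C@@]([C@H](C)CC(C)=O)(C)C(C)=O | intermediate
14 | (3R,4R)-3-(3-bromobut-3-en-1-yl)-3,4-dimethyl-6-(pyrrolidin-1-yl)hept-6-en-2-one (enamine) | C=C(Br)CC[C@@]([C@H](C)CC(=C)N1CCCC1)(C)C(C)=O | intermediate (not isolated)
15 | (4R,5R)-4-(3-bromobut-3-en-1-yl)-3-hydroxy-3,4,5-trimethylcyclohexan-1-one (ketol, either configuration at C3) | C=C(Br)CC[C@@]1(C)C(C)(O)CC(=O)C[C@H]1C | intermediate (not isolated)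
16 | (4R,5R)-4-(3-bromobut-3-en-1-yl)-3,4,5-trimethylcyclohex-2-en-1-one | C=C(Br)CC[C@@]1(C)C(C)=CC(=O)C[C@H]1C | intermediate
17 | (5E)-6,10-dimethylundeca-5,9-dien-2-one (geranylacetone) | CC(C)=CCC/C(C)=C/CCC(C)=O | starting material
18 | (5E)-9-bromo-10-hydroxy-6,10-dimethylundec-5-en-2-one (racemic bromohydrin) | CC(C)(O)C(Br)CC/C(C)=C/CCC(C)=O | intermediate (not isolated)
19 | (5E)-8-(3,3-dimethyloxiran-2-yl)-6-methyloct-5-en-2-one (racemic) | CC1(C)OC1CC/C(C)=C/CCC(C)=O | intermediate
20 | lithium (5E)-8-(3,3-dimethyloxiran-2-yl)-6-methylocta-1,5-dien-2-olate | CC1(C)OC1CC/C(C)=C/CCC(=C)O[Li] | intermediate (not isolated)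
21 | trimethyl{[(5E)-8-(3,3-dimethyloxiran-2-yl)-6-methylocta-1,5-dien-2-yl]oxy}silane | CC1(C)OC1CC/C(C)=C/CCC(=C)O[Si](C)(C)C | intermediate (not isolated)
22 | (5E)-1-bromo-8-(3,3-dimethyloxiran-2-yl)-6-methyloct-5-en-2-one | CC1(C)OC1CC/C(C)=C/CCC(=O)CBr | intermediate
23 | diethylphosphonoacetic acid | CCOP(=O)(CC(=O)O)OCC | starting material
24 | (5E)-8-(3,3-dimethyloxiran-2-yl)-6-methyl-2-oxooct-5-en-1-yl (diethoxyphosphoryl)acetate | CC1(C)OC1CC/C(C)=C/CCC(=O)COC(=O)CP(=O)(OCC)OCC | intermediate (not isolated)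
25 | 4-[(3E)-6-(3,3-dimethyloxiran-2-yl)-4-methylhex-3-en-1-yl]furan-2(5H)-one | CC1(C)OC1CC/C(C)=C/CCC2=CC(=O)OC2 | intermediate
26 | 4-[(3E)-7,8-dihydroxy-4,8-dimethylnon-3-en-1-yl]furan-2(5H)-one | CC(C)(O)C(O)CC/C(C)=C/CCC1=CC(=O)OC1 | intermediate (not isolated)
27 | (4E)-4-methyl-7-(5-oxo-2,5-dihydrofuran-3-yl)hept-4-enal | O=CCC/C(C)=C/CCC1=CC(=O)OC1 | intermediate
28 | (4R,5R)-4-[(4R,7E)-4-hydroxy-7-methyl-3-methylidene-10-(5-oxo-2,5-dihydrofuran-3-yl)dec-7-en-1-yl]-3,4,5-trimethylcyclohex-2-en-1-one | C=C(CC[C@@]1(C)C(C)=CC(=O)C[C@H]1C)[C@@H](CC/C(C)=C/CCC1=CC(=O)OC1)O | intermediate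
29 | (4R,7E)-7-methyl-3-methylidene-10-(5-oxo-2,5-dihydrofuran-3-yl)-1-[(1R,6R)-1,2,6-trimethyl-4-oxocyclohex-2-en-1-yl]dec-7-en-4-yl acetate | C=C(CC[C@@]1(C)C(C)=CC(=O)C[C@H]1C)[C@@H](CC/C(C)=C/CCC1=CC(=O)OC1)OC(C)=O | target

**Step count and risks**
Total step count: 15. Longest linear sequence: 10 steps (1, 2, 3, 5, 6, 7, 8, 9, 14, 15) from (R)-pent-4-en-2-ol; aldehyde 27 takes 4 steps (10–13) and triflate 7 one step (4).

Most likely to fail, step 14: facial control at the aldehyde may be incomplete, because the ring stereocentres are too remote to help and the epimers would be hard to separate, and oxidative addition of the 2-bromo-1-alkene may be slow. Fallback, setting out from 16 and 27: the coupling is run without the chiral ligand (CrCl2, NiCl2 cat., DMF, rt) to give the alcohol as both carbinol epimers F1. A Sharpless kinetic resolution (Ti(OiPr)4, L-(+)-diisopropyl tartrate, t-BuOOH, 4 Å MS, CH2Cl2, −20 °C, run to just past half conversion) should epoxidise the (4S)-epimer to the epoxy alcohol F2, which is removed by chromatography. The slow-reacting (4R)-alcohol that remains is 28, where the route continues.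

Second, step 9: the ring may close in the other direction (enol of the hindered acetyl group onto the C6 carbonyl), or the bond between the stereocentres may cleave by retro-Michael reaction. Fallback, setting out from 11: aminolysis with Me(MeO)NH·HCl and AlMe3 gives the hydroxy Weinreb amide F3, and Dess–Martin oxidation gives the keto amide F4. KOtBu in THF then forms the same ring bond by intramolecular acylation (only the methyl-side enolate can reach the amide through a six-membered transition state) to give the cyclohexane-1,3-dione F5. HC(OMe)3, MeOH and TsOH etherify the less hindered carbonyl to the vinylogous ester F6. MeLi with CeCl3 adds to the remaining carbonyl to give the tertiary carbinol F7, which aqueous HCl in the same flask converts (Stork–Danheiser transposition) to 16, where the route continues.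

Third, step 5: the homoallylic triflate may be lost by elimination or decomposition before C-alkylation, and proton transfer may cause over-alkylation. Fallback, setting out from 5: LiN(iPr)2 and allyl bromide give the allyl lactone F8, and LiN(iPr)2 and MeI then give the quaternary allyl lactone F9 with the same facial control as in step 6. Hydroboration with 9-BBN and oxidation with NaBO3 give the primary alcohol F10; Dess–Martin oxidation gives the aldehyde F11; the Ohira–Bestmann reagent (K2CO3, MeOH) gives the terminal alkyne F12. Bromoboration with B-bromo-9-BBN followed by AcOH gives the 2-bromo-1-alkene 11, where the route continues.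

**Further compounds**
F1 | step 14 | (4R,5R)-4-[(7E)-4-hydroxy-7-methyl-3-methylidene-10-(5-oxo-2,5-dihydrofuran-3-yl)dec-7-en-1-yl]-3,4,5-trimethylcyclohex-2-en-1-one (both epimers at the carbinol carbon) | C=C(CC[C@@]1(C)C(C)=CC(=O)C[C@H]1C)C(O)CC/C(C)=C/CCC1=CC(=O)OC1
F2 | step 14 | (4R,5R)-4-{2-[(2S)-2-[(1S,4E)-1-hydroxy-4-methyl-7-(5-oxo-2,5-dihydrofuran-3-yl)hept-4-en-1-yl]oxiran-2-yl]ethyl}-3,4,5-trimethylcyclohex-2-en-1-one | O[C@@H](CC/C(C)=C/CCC1=CC(=O)OC1)[C@]2(CC[C@@]3(C)C(C)=CC(=O)C[C@H]3C)CO2
F3 | step 9 | (2R,3R,5R)-2-(3-bromobut-3-en-1-yl)-5-hydroxy-N-methoxy-N,2,3-trimethylhexanamide | C=C(Br)CC[C@@]([C@H](C)C[C@@H](C)O)(C)C(=O)N(C)OC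
F4 | step 9 | (2R,3R)-2-(3-bromobut-3-en-1-yl)-N-methoxy-N,2,3-trimethyl-5-oxohexanamide | C=C(Br)CC[C@@]([C@H](C)CC(C)=O)(C)C(=O)N(C)OC
F5 | step 9 | (4R,5R)-4-(3-bromobut-3-en-1-yl)-4,5-dimethylcyclohexane-1,3-dione | C=C(Br)CC[C@@]1(C)C(=O)CC(=O)C[C@H]1C
F6 | step 9 | (5R,6R)-6-(3-bromobut-3-en-1-yl)-3-methoxy-5,6-dimethylcyclohex-2-en-1-one | C=C(Br)CC[C@@]1(C)C(=O)C=C(OC)C[C@H]1C
F7 | step 9 | (5R,6R)-6-(3-bromobut-3-en-1-yl)-3-methoxy-1,5,6-trimethylcyclohex-2-en-1-ol (either configuration at C1) | C=C(Br)CC[C@@]1(C)C(C)(O)C=C(OC)C[C@H]1C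
F8 | step 5 | (3S,4R,6R)-4,6-dimethyl-3-(prop-2-en-1-yl)tetrahydro-2H-pyran-2-one | C=CC[C@@H]1C(=O)O[C@H](C)C[C@H]1C
F9 | step 5 | (3R,4R,6R)-3,4,6-trimethyl-3-(prop-2-en-1-yl)tetrahydro-2H-pyran-2-one | C=CC[C@@]1(C)C(=O)O[C@H](C)C[C@H]1C
F10 | step 5 | (3R,4R,6R)-3-(3-hydroxypropyl)-3,4,6-trimethyltetrahydro-2H-pyran-2-one | OCCC[C@@]1(C)C(=O)O[C@H](C)C[C@H]1C
F11 | step 5 | 3-[(3R,4R,6R)-3,4,6-trimethyl-2-oxotetrahydro-2H-pyran-3-yl]propanal | O=CCC[C@@]1(C)C(=O)O[C@H](C)C[C@H]1C
F12 | step 5 | (3R,4R,6R)-3-(but-3-yn-1-yl)-3,4,6-trimethyltetrahydro-2H-pyran-2-one | C#CCC[C@@]1(C)C(=O)O[C@H](C)C[C@H]1C
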